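**Retrosynthetic overview**
- Aspergilol C ⇐ O‑silyl ether ⇐ ring C closed last by intramolecular carbonyl coupling (C10=C11) of a keto aldehyde.
- Keto aldehyde ⇐ C17–C18 alkylation of a ring A/B β‑keto ester with a ring D bromide.
- Ring B and the tetrasubstituted C1=C2 alkene ⇐ key step: [2+2] cycloaddition of a hydrindene silyl enol ether with a but‑2‑ynoate, then 4π electrocyclic ring opening (two‑carbon ring expansion, six‑ to eight‑membered).
- Ring A ⇐ ring‑closing metathesis on (+)‑dihydrocarvone (C6 and C9 bought; C5 set later by hydrogenation).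
- Ring D ⇐ (−)‑α‑thujone (C16 bought; C12, C13, C15 set from it). Order of ring formation: D (bought), A, B, C.

Assumption: carbons are numbered C1–C18 along the ring atoms of the given SMILES (C1 = alkene carbon bearing CH3; C2–C6 ring A; C7–C10 and C18 ring B; C11, C12, C16, C17 ring C; C13–C15 ring D).
Assumption: (+)‑dihydrocarvone 1 is used as sold (5R; trans/cis mixture at the enolisable C2, drawn trans; also one step from (R)‑carvone); (−)‑α‑thujone 9 and benzyl but‑2‑ynoate 5 are catalogue compounds.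

**Route**

Step 1
Reactants: 1 (+)-dihydrocarvone [(2R,5R)-2-methyl-5-(prop-1-en-2-yl)cyclohexan-1-one]
Product: 2 (3S,6R)-6-methyl-2-methylidene-3-(prop-1-en-2-yl)cyclohexan-1-one
Conditions: (CH2O)n, PhNHMe·CF3CO2H (0.3 equiv), THF, reflux
Reagents that add atoms: formaldehyde (as paraformaldehyde), C=O
Why: Mannich-type α-methylenation can eliminate only at the α-CH2 carbon, so the exocyclic enone forms regioselectively at the future C2 while the C9 methyl equilibrates to the trans arrangement; no new stereocenter.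

Step 2
Reactants: 2 (3S,6R)-6-methyl-2-methylidene-3-(prop-1-en-2-yl)cyclohexan-1-one
Product: 3 trimethyl{[(3S,6R)-6-methyl-3-(prop-1-en-2-yl)-2-(prop-2-en-1-yl)cyclohex-1-en-1-yl]oxy}silane
Conditions: CH2=CHMgBr, CuBr·SMe2 (10 mol%), TMSCl, THF, –78 °C
Reagents that add atoms: vinylmagnesium bromide, C=C[Mg]Br; chlorotrimethylsilane, C[Si](C)(C)Cl
Why: copper-catalysed conjugate addition to the exocyclic enone with in situ O-silylation gives the tetrasubstituted C10=C2 silyl enol ether regiospecifically, which enolisation of the 2,6-disubstituted ketone could not; no new stereocenter.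

Step 3
Reactants: 3 trimethyl{[(3S,6R)-6-methyl-3-(prop-1-en-2-yl)-2-(prop-2-en-1-yl)cyclohex-1-en-1-yl]oxy}silane
Product: 4 trimethyl{[(3aS,6R)-3,6-dimethyl-3a,4,5,6-tetrahydro-1H-inden-7-yl]oxy}silane
Conditions: second-generation Grubbs catalyst (5 mol%), CH2Cl2, 40 °C
Reagents that add atoms: none
Why: ring-closing metathesis of the allyl and isopropenyl groups closes ring A as the trisubstituted C4=C5 cyclopentene, the tetrasubstituted silyl enol ether being inert; no new stereocenter.

Step 4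
Reactants: 4 trimethyl{[(3aS,6R)-3,6-dimethyl-3a,4,5,6-tetrahydro-1H-inden-7-yl]oxy}silane; 5 benzyl but-2-ynoate
Product: 8 benzyl (5R,8S)-2,5,9-trimethyl-4-oxobicyclo[6.3.0]undeca-1,9-diene-3-carboxylate, via silyloxycyclobutene adduct 6 (not isolated), via ring-expanded silyl dienol ether 7 (not isolated)
Conditions: EtAlCl2 (1.1 equiv), CH2Cl2, –78 → 0 °C; PhMe, 80 °C; 1 M HCl, THF, 0 °C
Reagents that add atoms: none
Why: Lewis-acid-promoted [2+2] cycloaddition (nucleophilic C2 attacks the methyl-bearing alkyne carbon) gives a donor–acceptor cyclobutene whose 4π electrocyclic ring opening inserts C1 and C18 between C2 and C10, forming ring B with the Z C1=C2 alkene enforced by the eight-membered ring; C18 is an enolisable β-keto ester centre, so no stereocenter is fixed.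

Step 5
Reactants: 9 (−)-α-thujone [(1S,4R,5R)-4-methyl-1-(propan-2-yl)bicyclo[3.1.0]hexan-3-one]
Product: 10 4-[(benzyloxy)methyl]-4-methyl-1-(propan-2-yl)bicyclo[3.1.0]hexan-3-one (CH2OBn anti to the cyclopropane CH2)
Conditions: LiN(SiMe3)2 (0.95 equiv), THF, 25 °C, 2 h; BnOCH2Cl, –78 → 0 °C
Reagents that add atoms: benzyl chloromethyl ether, ClCOCc1ccccc1
Why: alkylation of the equilibrated, more substituted enolate occurs on the convex face anti to the cyclopropane methylene, setting quaternary C12 (C11 trans to the future C17).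

Step 6
Reactants: 10 4-[(benzyloxy)methyl]-4-methyl-1-(propan-2-yl)bicyclo[3.1.0]hexan-3-one
Product: 11 4-[(benzyloxy)methyl]-2-bromo-4-methyl-1-(propan-2-yl)bicyclo[3.1.0]hexan-3-one (bromide epimers)
Conditions: LiN(SiMe3)2, THF, –78 °C; NBS, –78 → 0 °C
Reagents that add atoms: N-bromosuccinimide, O=C1CCC(=O)N1Br
Why: enolate bromination can occur only at C14, the sole remaining enolisable position; the new C–Br centre is destroyed in the next step.

Step 7
Reactants: 11 4-[(benzyloxy)methyl]-2-bromo-4-methyl-1-(propan-2-yl)bicyclo[3.1.0]hexan-3-one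
Product: 12 5-[(benzyloxy)methyl]-4-(bromomethyl)-5-methyl-3-(propan-2-yl)cyclopent-2-en-1-one (CH2Br cis to the 5-methyl)
Conditions: Bu3SnSnBu3 (10 mol%), PhH, hν (sunlamp), 80 °C
Reagents that add atoms: none
Why: atom-transfer radical rearrangement, in which the α-keto cyclopropylcarbinyl radical opens its stereoelectronically aligned external C15–C17 bond and the primary radical abstracts bromine from 11; C16 is untouched and C15 becomes sp2.

Step 8
Reactants: 12 5-[(benzyloxy)methyl]-4-(bromomethyl)-5-methyl-3-(propan-2-yl)cyclopent-2-en-1-one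
Product: 13 5-[(benzyloxy)methyl]-4-(bromomethyl)-5-methyl-3-(propan-2-yl)cyclopent-2-en-1-ol (OH cis to the methyl)
Conditions: NaBH4, CeCl3·7H2O, MeOH, –40 °C
Reagents that add atoms: none
Why: Luche 1,2-reduction, hydride entering anti to the cis C12-methyl/C16-bromomethyl pair (benzyloxymethyl held in plane by cerium chelation), sets C13 with OH cis to the C12 methyl.

Step 9
Reactants: 13 5-[(benzyloxy)methyl]-4-(bromomethyl)-5-methyl-3-(propan-2-yl)cyclopent-2-en-1-ol
Product: 14 2-[(benzyloxy)methyl]-3-(bromomethyl)-2-methyl-4-(propan-2-yl)cyclopentan-1-ol (all four centres as in ring D of the target)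
Conditions: [Ir(cod)(py)(PCy3)]PF6 (5 mol%), H2 (1 atm), CH2Cl2, 25 °C
Reagents that add atoms: none
Why: hydroxyl-directed hydrogenation delivers H2 syn to the C13 hydroxyl, setting C15 with isopropyl trans to the bromomethyl group.

Step 10
Reactants: 14 2-[(benzyloxy)methyl]-3-(bromomethyl)-2-methyl-4-(propan-2-yl)cyclopentan-1-ol
Product: 15 tert-butyldimethylsilyl ether of 14
Conditions: TBSOTf, 2,6-lutidine, CH2Cl2, 0 °C
Reagents that add atoms: tert-butyldimethylsilyl triflate, CC(C)(C)[Si](C)(C)OS(=O)(=O)C(F)(F)F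
Why: silylation protects the hindered secondary C13 alcohol for the oxidation and carbonyl coupling to come; no stereocenter changes.

Step 11
Reactants: 8 benzyl (5R,8S)-2,5,9-trimethyl-4-oxobicyclo[6.3.0]undeca-1,9-diene-3-carboxylate; 15 tert-butyldimethylsilyl ether of 14
Product: 16 C18-alkylated β-keto ester (benzyl ester, benzyl ether, TBS ether; C18 quaternary, either epimer)
Conditions: Cs2CO3, Bu4NI (10 mol%), DMF, 60 °C
Reagents that add atoms: none
Why: SN2 C-alkylation of the soft β-keto ester anion by the primary halide (iodide formed in situ) makes the C17–C18 bond; the C18 centre is reset in the next step.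

Step 12
Reactants: 16 C18-alkylated β-keto ester
Product: 18 seco-ring-C keto alcohol (C10 ketone, C11 primary alcohol, ring A saturated), via β-keto acid 17 (not isolated)
Conditions: H2 (1 atm), 10% Pd/C, EtOAc, 25 °C; then 50 °C
Reagents that add atoms: none
Why: hydrogenolysis removes both benzyl groups, the β-keto acid decarboxylates, and H2 adds to C4=C5 from the C6–H face (anti to C7), setting the C5 methyl cis to C7; C18 (α-keto and allylic) remains epimerisable and is fixed in step 14.

Step 13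
Reactants: 18 seco-ring-C keto alcohol
Product: 19 keto aldehyde (C10 ketone, C11 aldehyde)
Conditions: Dess–Martin periodinane, NaHCO3, CH2Cl2, 0 → 25 °C
Reagents that add atoms: none
Why: buffered Dess–Martin oxidation gives the non-enolisable neopentyl aldehyde without touching the base-sensitive C9 and C18 centres.

Step 14
Reactants: 19 keto aldehyde
Product: 20 13-O-(tert-butyldimethylsilyl)aspergilol C
Conditions: TiCl3(DME)1.5, Zn–Cu, DME, reflux, syringe-pump addition
Reagents that add atoms: none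
Why: intramolecular McMurry coupling of ketone and aldehyde closes ring C as the C10=C11 alkene; the chair-like pinacolate places the C18–C1 bond equatorial, so the labile C18 centre ends with H18 cis to H16.

Step 15
Reactants: 20 13-O-(tert-butyldimethylsilyl)aspergilol C
Product: 21 aspergilol C
Conditions: Bu4NF, THF, 50 °C
Reagents that add atoms: none
Why: fluoride desilylation frees the C13 alcohol without touching the two alkenes or any stereocenter.

**Compound list**
1 | (+)-dihydrocarvone, (2R,5R)-2-methyl-5-(prop-1-en-2-yl)cyclohexan-1-one | C[C@@H]1CC[C@H](CC1=O)C(C)=C | starting material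
2 | (3S,6R)-6-methyl-2-methylidene-3-(prop-1-en-2-yl)cyclohexan-1-one | C[C@@H]1CC[C@H](C(=C)C1=O)C(C)=C | intermediate
3 | trimethyl{[(3S,6R)-6-methyl-3-(prop-1-en-2-yl)-2-(prop-2-en-1-yl)cyclohex-1-en-1-yl]oxy}silane | C[C@@H]1CC[C@H](C(CC=C)=C1O[Si](C)(C)C)C(C)=C | intermediate
4 | trimethyl{[(3aS,6R)-3,6-dimethyl-3a,4,5,6-tetrahydro-1H-inden-7-yl]oxy}silane | C[C@@H]1CC[C@H]2C(C)=CCC2=C1O[Si](C)(C)C | intermediate
5 | benzyl but-2-ynoate | CC#CC(=O)OCc1ccccc1 | starting material
6 | silyloxycyclobutene adduct (cyclobutene fused at C2–C10; the two new ring-fusion centres unassigned, both lost on opening) | C[C@@H]1CC[C@H]2C(C)=CCC23C(C)=C(C(=O)OCc4ccccc4)C13O[Si](C)(C)C | intermediate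
7 | ring-expanded silyl dienol ether (Z,Z-diene in ring B) | C[C@@H]1CC[C@H]2C(C)=CC\C2=C(/C)\C(C(=O)OCc3ccccc3)=C1\O[Si](C)(C)C | intermediate
8 | benzyl (5R,8S)-2,5,9-trimethyl-4-oxobicyclo[6.3.0]undeca-1,9-diene-3-carboxylate (C3 of this name = C18, epimers/enol) | C[C@@H]1CC[C@H]2C(C)=CC\C2=C(/C)C(C(=O)OCc3ccccc3)C1=O | intermediate
9 | (−)-α-thujone, (1S,4R,5R)-4-methyl-1-(propan-2-yl)bicyclo[3.1.0]hexan-3-one | CC(C)[C@@]12C[C@@H]1[C@@H](C)C(=O)C2 | starting material
10 | 4-[(benzyloxy)methyl]-4-methyl-1-(propan-2-yl)bicyclo[3.1.0]hexan-3-one, CH2OBn anti to the cyclopropane CH2 | CC(C)[C@@]12C[C@@H]1[C@@](C)(COCc3ccccc3)C(=O)C2 | intermediate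
11 | 2-bromo derivative of 10 (bromide epimers) | CC(C)[C@@]12C[C@@H]1[C@@](C)(COCc3ccccc3)C(=O)C2Br | intermediate
12 | 5-[(benzyloxy)methyl]-4-(bromomethyl)-5-methyl-3-(propan-2-yl)cyclopent-2-en-1-one, CH2Br cis to 5-methyl | CC(C)C1=CC(=O)[C@](C)(COCc2ccccc2)[C@H]1CBr | intermediate
13 | 5-[(benzyloxy)methyl]-4-(bromomethyl)-5-methyl-3-(propan-2-yl)cyclopent-2-en-1-ol, OH cis to methyl | CC(C)C1=C[C@@H](O)[C@](C)(COCc2ccccc2)[C@H]1CBr | intermediate
14 | 2-[(benzyloxy)methyl]-3-(bromomethyl)-2-methyl-4-(propan-2-yl)cyclopentan-1-ol, isopropyl trans to CH2Br | CC(C)[C@@H]1C[C@@H](O)[C@](C)(COCc2ccccc2)[C@H]1CBr | intermediate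
15 | tert-butyldimethylsilyl ether of 14 | CC(C)[C@@H]1C[C@@H](O[Si](C)(C)C(C)(C)C)[C@](C)(COCc2ccccc2)[C@H]1CBr | intermediate
16 | C18-alkylated β-keto ester (C18 quaternary, unassigned) | C[C@@H]1CC[C@H]2C(C)=CC\C2=C(/C)C(C(=O)OCc3ccccc3)(C[C@H]4[C@H](C(C)C)C[C@@H](O[Si](C)(C)C(C)(C)C)[C@]4(C)COCc5ccccc5)C1=O | intermediate
17 | β-keto acid (debenzylated, ring A saturated) | C[C@@H]1CC[C@H]2[C@@H](C)CC\C2=C(/C)C(C(=O)O)(C[C@H]3[C@H](C(C)C)C[C@@H](O[Si](C)(C)C(C)(C)C)[C@]3(C)CO)C1=O | intermediate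
18 | seco-ring-C keto alcohol (C18 drawn as needed, epimerisable) | C[C@@H]1CC[C@H]2[C@@H](C)CC\C2=C(/C)[C@@H](C[C@H]3[C@H](C(C)C)C[C@@H](O[Si](C)(C)C(C)(C)C)[C@]3(C)CO)C1=O | intermediate
19 | keto aldehyde | C[C@@H]1CC[C@H]2[C@@H](C)CC\C2=C(/C)[C@@H](C[C@H]3[C@H](C(C)C)C[C@@H](O[Si](C)(C)C(C)(C)C)[C@]3(C)C=O)C1=O | intermediate
20 | 13-O-(tert-butyldimethylsilyl)aspergilol C | C/C1=C2\CC[C@H](C)[C@@H]2CC[C@@H](C)C2=C[C@@]3(C)[C@H](O[Si](C)(C)C(C)(C)C)C[C@@H](C(C)C)[C@@H]3C[C@@H]21 | intermediate
21 | aspergilol C | C/C1=C2\CC[C@H](C)[C@@H]2CC[C@@H](C)C2=C[C@@]3(C)[C@H](O)C[C@@H](C(C)C)[C@@H]3C[C@@H]21 | target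

**Count**
Total steps: 15. Longest linear sequence: 11 steps (9 → 21, steps 5–15).

**Three steps most likely to fail**

Step 4 (ring expansion). The cycloaddition must join the fully substituted ring-fusion carbon C2 to the methyl-bearing alkyne carbon, and the cyclobutene must open without the C1=C2 alkene drifting into conjugation. The fallback sets out from 4 and returns at 18. MeLi (THF, 0 °C) releases the lithium enolate, which is added to 1-(phenylsulfonyl)prop-1-yne. Michael addition, four-membered aldol closure and alkoxide-driven fragmentation give β-keto sulfone F1. Alkylation with 15 (Cs2CO3, DMF) gives alkylated keto sulfone F2, and H2 over Pd/C gives debenzylated, ring-A-saturated keto sulfone F3. Al–Hg then removes the sulfone to give 18.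

Step 11 (alkylation). A tertiary carbanion must displace a β-branched primary halide. The fallback sets out from 8 and 15 and returns at 18. H2 over Pd/C turns 8 into bicyclic ketone F4 (debenzylation, decarboxylation, C4=C5 hydrogenation). Kornblum oxidation of 15 (DMSO, NaHCO3, 110 °C) gives aldehyde F5. Kinetic aldol at the allylic C18 methylene (LiN(i-Pr)2, –78 °C), then MsCl/Et3N and DBU, gives cross-conjugated enone F6. Conjugate reduction with [(Ph3P)CuH]6 gives benzyl ether ketone F7, and H2 over Pd(OH)2/C cleaves the benzyl ether to give 18.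

Step 14 (McMurry closure and the C18 centre). The β,γ-unsaturated ketone can epimerise at C9 or slip into conjugation under Lewis-acidic low-valent titanium, and the C18 outcome rests on the chair-like coupling argument. The fallback sets out from 19 and returns at 20. Cp2TiMe2 (toluene, 70 °C) methylenates both carbonyls under non-acidic conditions to give diene F8. Second-generation Grubbs catalyst then closes ring C by ring-closing metathesis to the trisubstituted C10=C11 alkene of 20.

**Further compounds**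
F1 | step 4 | β-keto sulfone (phenylsulfonyl in place of the benzyl ester of 8) | C[C@@H]1CC[C@H]2C(C)=CC\C2=C(/C)C(S(=O)(=O)c3ccccc3)C1=O
F2 | step 4 | C18-alkylated keto sulfone | C[C@@H]1CC[C@H]2C(C)=CC\C2=C(/C)C(S(=O)(=O)c3ccccc3)(C[C@H]4[C@H](C(C)C)C[C@@H](O[Si](C)(C)C(C)(C)C)[C@]4(C)COCc5ccccc5)C1=O
F3 | step 4 | debenzylated, ring-A-saturated keto sulfone | C[C@@H]1CC[C@H]2[C@@H](C)CC\C2=C(/C)C(S(=O)(=O)c3ccccc3)(C[C@H]4[C@H](C(C)C)C[C@@H](O[Si](C)(C)C(C)(C)C)[C@]4(C)CO)C1=O
F4 | step 11 | bicyclic ketone (C18 methylene, ring A saturated) | C[C@@H]1CC[C@H]2[C@@H](C)CC\C2=C(/C)CC1=O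
F5 | step 11 | ring D aldehyde (C17 formyl) | CC(C)[C@@H]1C[C@@H](O[Si](C)(C)C(C)(C)C)[C@](C)(COCc2ccccc2)[C@H]1C=O
F6 | step 11 | cross-conjugated enone (C18=C17) | C[C@@H]1CC[C@H]2[C@@H](C)CC\C2=C(/C)C(=C[C@H]3[C@H](C(C)C)C[C@@H](O[Si](C)(C)C(C)(C)C)[C@]3(C)COCc4ccccc4)C1=O
F7 | step 11 | benzyl ether ketone (benzyl ether of 18) | C[C@@H]1CC[C@H]2[C@@H](C)CC\C2=C(/C)[C@@H](C[C@H]3[C@H](C(C)C)C[C@@H](O[Si](C)(C)C(C)(C)C)[C@]3(C)COCc4ccccc4)C1=O
F8 | step 14 | diene (C10 methylidene, C12 vinyl) | C[C@@H]1CC[C@H]2[C@@H](C)CC\C2=C(/C)[C@@H](C[C@H]3[C@H](C(C)C)C[C@@H](O[Si](C)(C)C(C)(C)C)[C@]3(C)C=C)C1=C
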